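Cuts: first C12–C13 (aldol; the lactone ring is bought intact). Then C4–C5 and C9–C10 in one stroke, which unfolds rings A and B to an acyclic epoxy-diene-allylsilane. Then along the chain: C3=C4 (Z-olefination), C1–C2 and C6–C7 (two [3,3] shifts), C5–C10 and C8–C9 (two vinyl-metal additions).
Enabling feature: in ring A the C3 carbinol next to quaternary C4(CH3)(CH2OH) is an opened 2,3-epoxy alcohol. C4, C5=C10 and C9=C8 stand in a 1,5-relation as in a polyprenoid. The exocyclic C8=C17 methylene beside C9 in ring B is the footprint of an allylsilane terminator.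
Forward: the chain grows linearly from C12 to C19 and the oxirane is installed last. One Lewis-acid event then closes ring A together with ring B. No ring is closed after it, and the butanolide is joined as a ready-made ring.
Stereochemistry: C3/C4 come from Sharpless epoxidation of the Z-allylic alcohol (C4 is inverted on opening, so CH2O ends axial). C5, C10 and C9 are relayed by the C5=C10 and C8=C9 geometries through a chair–chair fold. C14 comes from (S)-3-hydroxy-γ-butyrolactone, C13 forms anti to its oxygen, and C12 comes from a syn-selective zirconium aldol.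

Key step: step 11

Remark: labdane numbering is used (decalin C1–C10; C17 exocyclic CH2; C18 = C4-CH3; C19 = C4-CH2O; C20 = C10-CH3; side chain C11–C16 with C16 the lactone carbonyl). The target is then (3R,4R,5S,9R,10S,12S,13S,14S). All carbon building blocks used as starting materials are taken as catalogue items.

Step 1
Reactants: 1 (2-bromoallyl)trimethylsilane; 2 3-(benzyloxy)propanal
Product: 4 (±)-1-(benzyloxy)-4-[(trimethylsilyl)methyl]pent-4-en-3-ol, via [1-(trimethylsilylmethyl)vinyl]magnesium bromide 3 (not isolated)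
Conditions: Mg, THF, reflux; then 2, −78 → 0 °C; aq NH4Cl
Reagents that add atoms: none
Why: Grignard addition of an α-(silylmethyl)vinylmagnesium halide to an aldehyde is routine, the allylsilane is inert to it, and the new carbinol centre (C9) may be racemic because step 2 erases it.

Step 2
Reactants: 4 (±)-1-(benzyloxy)-4-[(trimethylsilyl)methyl]pent-4-en-3-ol; 5 triethyl orthoacetate
Product: 7 ethyl (4Z)-7-(benzyloxy)-4-[(trimethylsilyl)methyl]hept-4-enoate, via mixed ketene acetal 6 (not isolated)
Conditions: 5 (excess), EtCO2H (cat.), 140 °C, EtOH distilled off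
Reagents that add atoms: none
Why: The Johnson–Claisen rearrangement should pass through a chair with the C11 chain equatorial, which moves the double bond to C8=C9 with C11 trans to the new C7–C6 chain (Z only because CH2Si outranks CH2C), and the weak carboxylic acid catalyst should not protodesilylate the allylsilane.

Step 3
Reactants: 7 ethyl (4Z)-7-(benzyloxy)-4-[(trimethylsilyl)methyl]hept-4-enoate
Product: 8 (4Z)-7-(benzyloxy)-4-[(trimethylsilyl)methyl]hept-4-enal
Conditions: DIBAL-H (1.05 equiv), CH2Cl2, −78 °C; Rochelle salt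
Reagents that add atoms: none
Why: Partial DIBAL-H reduction of an ester stops at the aluminium hemiacetal at −78 °C, and the ether, alkene and silane do not react.

Step 4
Reactants: 8 (4Z)-7-(benzyloxy)-4-[(trimethylsilyl)methyl]hept-4-enal; 9 isopropenylmagnesium bromide
Product: 10 (±)-(6Z)-9-(benzyloxy)-2-methyl-6-[(trimethylsilyl)methyl]nona-1,6-dien-3-ol
Conditions: THF, −78 → 0 °C; aq NH4Cl
Reagents that add atoms: none
Why: 1,2-Grignard addition gives the 2-methylallylic alcohol needed for the second [3,3] shift, and its carbinol configuration (C5) is irrelevant because step 5 erases it.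

Step 5
Reactants: 10 (±)-(6Z)-9-(benzyloxy)-2-methyl-6-[(trimethylsilyl)methyl]nona-1,6-dien-3-ol; 5 triethyl orthoacetate
Product: 12 ethyl (4E,8Z)-11-(benzyloxy)-4-methyl-8-[(trimethylsilyl)methyl]undeca-4,8-dienoate, via mixed ketene acetal 11 (not isolated)
Conditions: 5 (excess), EtCO2H (cat.), 140 °C, EtOH distilled off
Reagents that add atoms: none
Why: A second Johnson–Claisen rearrangement through a chair with the C6 chain equatorial sets the E geometry of C5=C10, the classical route to E-trisubstituted 1,5-dienes.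

Step 6
Reactants: 12 ethyl (4E,8Z)-11-(benzyloxy)-4-methyl-8-[(trimethylsilyl)methyl]undeca-4,8-dienoate
Product: 13 (4E,8Z)-11-(benzyloxy)-4-methyl-8-[(trimethylsilyl)methyl]undeca-4,8-dienal
Conditions: DIBAL-H (1.05 equiv), CH2Cl2, −78 °C; Rochelle salt
Reagents that add atoms: none
Why: This is the same partial ester reduction as in step 3, and both alkene geometries are untouched.

Step 7
Reactants: 13 (4E,8Z)-11-(benzyloxy)-4-methyl-8-[(trimethylsilyl)methyl]undeca-4,8-dienal; 14 ethyl 2-[bis(2,2,2-trifluoroethoxy)phosphoryl]propanoate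
Product: 16 ethyl (2Z,6E,10Z)-13-(benzyloxy)-2,6-dimethyl-10-[(trimethylsilyl)methyl]trideca-2,6,10-trienoate, via potassium phosphonate carbanion 15 (not isolated)
Conditions: KHMDS, 18-crown-6, THF, −78 °C
Reagents that add atoms: none
Why: In the Still–Gennari variant of the Horner–Wadsworth–Emmons reaction the electron-poor phosphonate eliminates fast and irreversibly from the kinetic adduct, which should give the Z-enoate with the ester carbon (C19) cis to C2.

Step 8
Reactants: 16 ethyl (2Z,6E,10Z)-13-(benzyloxy)-2,6-dimethyl-10-[(trimethylsilyl)methyl]trideca-2,6,10-trienoate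
Product: 17 (2Z,6E,10Z)-13-(benzyloxy)-2,6-dimethyl-10-[(trimethylsilyl)methyl]trideca-2,6,10-trien-1-ol
Conditions: DIBAL-H (2.5 equiv), CH2Cl2, −78 → 0 °C; Rochelle salt
Reagents that add atoms: none
Why: DIBAL-H reduces enoates cleanly in the 1,2-sense to allylic alcohols without touching the Z geometry.

Step 9
Reactants: 17 (2Z,6E,10Z)-13-(benzyloxy)-2,6-dimethyl-10-[(trimethylsilyl)methyl]trideca-2,6,10-trien-1-ol
Product: 18 {(2S,3R)-3-[(3E,7Z)-10-(benzyloxy)-3-methyl-7-[(trimethylsilyl)methyl]deca-3,7-dien-1-yl]-2-methyloxiran-2-yl}methanol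
Conditions: Ti(OiPr)4 (20 mol %), L-(+)-diethyl tartrate (24 mol %), t-BuOOH, 4 Å MS, CH2Cl2, −20 °C
Reagents that add atoms: tert-butyl hydroperoxide, CC(C)(C)OO
Why: In the Sharpless asymmetric epoxidation the titanium–tartrate complex binds the allylic alcohol so that only C3=C4 is oxidised, L-(+)-tartrate should deliver oxygen to the face that gives the (2S,3R)-oxirane (C4 S, C3 R), and the syn addition keeps CH2OH cis to the C2 chain.

Step 10
Reactants: 18 {(2S,3R)-3-[(3E,7Z)-10-(benzyloxy)-3-methyl-7-[(trimethylsilyl)methyl]deca-3,7-dien-1-yl]-2-methyloxiran-2-yl}methanol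
Product: 19 tert-butyldimethylsilyl ether of 18, (2S,3R)
Conditions: TBSCl, imidazole, CH2Cl2, 0 °C → rt
Reagents that add atoms: tert-butyldimethylsilyl chloride, CC(C)(C)[Si](C)(C)Cl
Why: This is a standard silylation with a base too weak for Payne rearrangement, and the TBS ether keeps the C19 oxygen from quenching the Lewis acid in step 11 and stays to the end.

Step 11
Reactants: 19 tert-butyldimethylsilyl ether of 18, (2S,3R)
Product: 20 (3R,4R,5S,9R,10S)-12-(benzyloxy)-19-[(tert-butyldimethylsilyl)oxy]-13,14,15,16-tetranorlabd-8(17)-en-3-ol (trans-decalin, equatorial 3-OH, axial C4-CH2OTBS cis to C10-CH3, equatorial C9 side chain)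
Conditions: MeAlCl2 (2.5 equiv), CH2Cl2, −78 °C; aq Rochelle salt
Reagents that add atoms: none
Why: MeAlCl2 binds the oxirane oxygen and the C4–O bond ionises with anti (SN2-like) participation of the C5=C10 π bond, the developing C10 cation is taken up by C9 of the allylsilane, and the β-silyl cation at C8 loses Me3SiCl, which places the alkene only at C8=C17. The closest known reaction type is the Lewis-acid-induced, epoxide-initiated polyene cyclization with allylsilane termination. Ring A closes 6-endo at the oxirane (attack at the distal, tertiary C4) and 6-endo-trig at C5=C10, and ring B closes 6-endo-trig at C9=C8, both in a chair–chair fold. C3 keeps the oxirane configuration and its O–Al group lies equatorial, which fixes the absolute sense; C4 is inverted, so the CH2OTBS group that was cis to the chain becomes axial; C5 and C10 follow from anti addition across the E alkene (trans-decalin); C9 follows from the C8=C9 geometry (C11 trans to C7), which puts the side chain equatorial. The step needs opening at C4 rather than C3, cyclization rather than a 1,2-hydride shift to the C3 ketone, and exocyclic termination; the tertiary centre, the nucleophilic trisubstituted alkene poised for a six-membered closure and the β-silicon effect secure these, while the silyl and benzyl ethers should be inert at −78 °C and any capture of C8 by the benzyl ether oxygen is reversible whereas loss of silicon is not.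

Step 12
Reactants: 20 (3R,4R,5S,9R,10S)-12-(benzyloxy)-19-[(tert-butyldimethylsilyl)oxy]-13,14,15,16-tetranorlabd-8(17)-en-3-ol
Product: 21 (3R,4R,5S,9R,10S)-12-(benzyloxy)-3,19-bis[(tert-butyldimethylsilyl)oxy]-13,14,15,16-tetranorlabd-8(17)-ene
Conditions: TBSOTf, 2,6-lutidine, CH2Cl2, 0 °C
Reagents that add atoms: tert-butyldimethylsilyl triflate, CC(C)(C)[Si](C)(C)OS(=O)(=O)C(F)(F)F
Why: Silyl triflate silylation is the usual answer to a hindered equatorial carbinol next to a quaternary carbon, and it removes the last acidic proton before the strongly basic steps 13 and 15.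

Step 13
Reactants: 21 (3R,4R,5S,9R,10S)-12-(benzyloxy)-3,19-bis[(tert-butyldimethylsilyl)oxy]-13,14,15,16-tetranorlabd-8(17)-ene
Product: 22 (3R,4R,5S,9R,10S)-3,19-bis[(tert-butyldimethylsilyl)oxy]-13,14,15,16-tetranorlabd-8(17)-en-12-ol
Conditions: Li, NH3(l)/THF, −78 °C; solid NH4Cl
Reagents that add atoms: none
Why: Dissolving-metal cleavage of a benzyl ether is fast, and the isolated 1,1-disubstituted alkene and the silyl ethers are not reduced.

Step 14
Reactants: 22 (3R,4R,5S,9R,10S)-3,19-bis[(tert-butyldimethylsilyl)oxy]-13,14,15,16-tetranorlabd-8(17)-en-12-ol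
Product: 23 (3R,4R,5S,9R,10S)-3,19-bis[(tert-butyldimethylsilyl)oxy]-13,14,15,16-tetranorlabd-8(17)-en-12-al
Conditions: Dess–Martin periodinane, CH2Cl2, 0 °C → rt
Reagents that add atoms: none
Why: Dess–Martin oxidation is near neutral and stops at the aldehyde, no stereocentre is α to the new carbonyl, and the exocyclic alkene is untouched.

Step 15
Reactants: 23 (3R,4R,5S,9R,10S)-3,19-bis[(tert-butyldimethylsilyl)oxy]-13,14,15,16-tetranorlabd-8(17)-en-12-al; 24 (S)-3-hydroxy-γ-butyrolactone
Product: 27 (3S,4S)-3-[(1S)-2-{(1R,4aS,5R,6R,8aS)-6-(TBSO)-5-(TBSOCH2)-5,8a-dimethyl-2-methylidenedecahydronaphthalen-1-yl}-1-hydroxyethyl]-4-hydroxyoxolan-2-one (3,19-bis-TBS ether of the target), via dilithio β-oxido enolate 25 (not isolated), via bis(chlorozirconocene) β-oxido enolate 26 (not isolated)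
Conditions: 24 (2.5 equiv), LDA (2 equiv per 24), THF, −78 °C; Cp2ZrCl2 (2 equiv per 24), −78 → −50 °C; 23, −78 °C; aq NH4Cl
Reagents that add atoms: none
Why: Proposed new method: double deprotonation gives the β-oxido enolate, whose alkoxide is too poor a leaving group for E1cB loss (a Fráter–Seebach-type dianion whose lithium alkylations and aldol additions occur trans to the oxygen), so C13 should form anti to the C14–O substituent; the ring locks the enolate as E(O), for which a lithium Zimmerman–Traxler chair would give the unwanted 12,13-anti adduct, whereas chlorozirconocene enolates give syn aldols from either enolate geometry because the Cp ligands push E(O)-enolates into a boat-like closed transition state, and this should deliver 12S; the closest known reaction types are the zirconium-enolate syn aldol of ketone, ester and amide enolates and the lithium aldol of this dianion, and what is new is their combination on a β-metal-oxido lactone enolate.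

Step 16
Reactants: 27 3,19-bis-TBS ether of the target
Product: 28 (3S,4S)-4-hydroxy-3-[(1S)-1-hydroxy-2-{(1R,4aS,5R,6R,8aS)-6-hydroxy-5-(hydroxymethyl)-5,8a-dimethyl-2-methylidenedecahydronaphthalen-1-yl}ethyl]oxolan-2-one (target)
Conditions: HF·pyridine, THF, 0 °C → rt
Reagents that add atoms: none
Why: Fluoride-driven Si–O cleavage in a weakly acidic medium avoids the retro-aldol and E1cB pathways that a basic fluoride source would open in the β,β'-dihydroxy lactone, and it touches no stereocentre.

Compound list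
1 | (2-bromoallyl)trimethylsilane | C=C(Br)C[Si](C)(C)C | starting material
2 | 3-(benzyloxy)propanal | O=CCCOCc1ccccc1 | starting material
3 | [1-(trimethylsilylmethyl)vinyl]magnesium bromide | C=C([Mg]Br)C[Si](C)(C)C | intermediate
4 | (±)-1-(benzyloxy)-4-[(trimethylsilyl)methyl]pent-4-en-3-ol | C=C(C[Si](C)(C)C)C(O)CCOCc1ccccc1 | intermediate
5 | triethyl orthoacetate | CCOC(C)(OCC)OCC | starting material
6 | mixed ketene acetal of 4 | C=C(OCC)OC(CCOCc1ccccc1)C(=C)C[Si](C)(C)C | intermediate
7 | ethyl (4Z)-7-(benzyloxy)-4-[(trimethylsilyl)methyl]hept-4-enoate | CCOC(=O)CC/C(C[Si](C)(C)C)=C/CCOCc1ccccc1 | intermediate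
8 | (4Z)-7-(benzyloxy)-4-[(trimethylsilyl)methyl]hept-4-enal | O=CCC/C(C[Si](C)(C)C)=C/CCOCc1ccccc1 | intermediate
9 | isopropenylmagnesium bromide | C=C(C)[Mg]Br | starting material
10 | (±)-(6Z)-9-(benzyloxy)-2-methyl-6-[(trimethylsilyl)methyl]nona-1,6-dien-3-ol | C=C(C)C(O)CC/C(C[Si](C)(C)C)=C/CCOCc1ccccc1 | intermediate
11 | mixed ketene acetal of 10 | C=C(OCC)OC(CC/C(C[Si](C)(C)C)=C/CCOCc1ccccc1)C(C)=C | intermediate
12 | ethyl (4E,8Z)-11-(benzyloxy)-4-methyl-8-[(trimethylsilyl)methyl]undeca-4,8-dienoate | CCOC(=O)CC/C(C)=C/CC/C(C[Si](C)(C)C)=C/CCOCc1ccccc1 | intermediate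
13 | (4E,8Z)-11-(benzyloxy)-4-methyl-8-[(trimethylsilyl)methyl]undeca-4,8-dienal | O=CCC/C(C)=C/CC/C(C[Si](C)(C)C)=C/CCOCc1ccccc1 | intermediate
14 | ethyl 2-[bis(2,2,2-trifluoroethoxy)phosphoryl]propanoate | CCOC(=O)C(C)P(=O)(OCC(F)(F)F)OCC(F)(F)F | starting material
15 | potassium carbanion of 14 | [K+].CCOC(=O)[C-](C)P(=O)(OCC(F)(F)F)OCC(F)(F)F | intermediate
16 | ethyl (2Z,6E,10Z)-13-(benzyloxy)-2,6-dimethyl-10-[(trimethylsilyl)methyl]trideca-2,6,10-trienoate | CCOC(=O)/C(C)=C\CC/C(C)=C/CC/C(C[Si](C)(C)C)=C/CCOCc1ccccc1 | intermediate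
17 | (2Z,6E,10Z)-13-(benzyloxy)-2,6-dimethyl-10-[(trimethylsilyl)methyl]trideca-2,6,10-trien-1-ol | OC/C(C)=C\CC/C(C)=C/CC/C(C[Si](C)(C)C)=C/CCOCc1ccccc1 | intermediate
18 | {(2S,3R)-3-[(3E,7Z)-10-(benzyloxy)-3-methyl-7-[(trimethylsilyl)methyl]deca-3,7-dien-1-yl]-2-methyloxiran-2-yl}methanol | OC[C@]1(C)O[C@@H]1CC/C(C)=C/CC/C(C[Si](C)(C)C)=C/CCOCc2ccccc2 | intermediate
19 | TBS ether of 18 | CC(C)(C)[Si](C)(C)OC[C@]1(C)O[C@@H]1CC/C(C)=C/CC/C(C[Si](C)(C)C)=C/CCOCc2ccccc2 | intermediate
20 | (3R,4R,5S,9R,10S)-12-(benzyloxy)-19-(TBSO)-13,14,15,16-tetranorlabd-8(17)-en-3-ol | C=C1CC[C@@H]2[C@](C)(CO[Si](C)(C)C(C)(C)C)[C@H](O)CC[C@@]2(C)[C@@H]1CCOCc3ccccc3 | intermediate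
21 | (3R,4R,5S,9R,10S)-12-(benzyloxy)-3,19-bis(TBSO)-13,14,15,16-tetranorlabd-8(17)-ene | C=C1CC[C@@H]2[C@](C)(CO[Si](C)(C)C(C)(C)C)[C@H](O[Si](C)(C)C(C)(C)C)CC[C@@]2(C)[C@@H]1CCOCc3ccccc3 | intermediate
22 | (3R,4R,5S,9R,10S)-3,19-bis(TBSO)-13,14,15,16-tetranorlabd-8(17)-en-12-ol | C=C1CC[C@@H]2[C@](C)(CO[Si](C)(C)C(C)(C)C)[C@H](O[Si](C)(C)C(C)(C)C)CC[C@@]2(C)[C@@H]1CCO | intermediate
23 | (3R,4R,5S,9R,10S)-3,19-bis(TBSO)-13,14,15,16-tetranorlabd-8(17)-en-12-al | C=C1CC[C@@H]2[C@](C)(CO[Si](C)(C)C(C)(C)C)[C@H](O[Si](C)(C)C(C)(C)C)CC[C@@]2(C)[C@@H]1CC=O | intermediate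
24 | (S)-3-hydroxy-γ-butyrolactone | O=C1C[C@H](O)CO1 | starting material
25 | dilithio β-oxido enolate of 24 | [Li]OC1=C[C@H](O[Li])CO1 | intermediate
26 | bis(chlorozirconocene) β-oxido enolate of 24 | [Cl-].[Cl-].[Zr+4].[Zr+4].[cH-]1cccc1.[cH-]1cccc1.[cH-]1cccc1.[cH-]1cccc1.[O-]C1=C[C@H]([O-])CO1 | intermediate
27 | 3,19-bis-TBS ether of the target, (12S,13S,14S) | C=C1CC[C@@H]2[C@](C)(CO[Si](C)(C)C(C)(C)C)[C@H](O[Si](C)(C)C(C)(C)C)CC[C@@]2(C)[C@@H]1C[C@H](O)[C@@H]1C(=O)OC[C@H]1O | intermediate
28 | CNP0113086.2, (3R,4R,5S,9R,10S,12S,13S,14S) | C=C1CC[C@@H]2[C@](C)(CO)[C@H](O)CC[C@@]2(C)[C@@H]1C[C@H](O)[C@@H]1C(=O)OC[C@H]1O | target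

Total step count: 16. Longest linear sequence: 16 steps (from 1 and 2 to 28).

Steps most likely to fail

Step 15. Possible failures:
- weak discrimination between boat and chair, and so at C12
- incomplete lithium-to-zirconium exchange
- β-elimination of the metal alkoxide from the enolate on warming
- retro-aldol on work-up

The fallback sets out from 23 and comes back at 27. It makes C12 as a ketone and sets it by 1,3-induction from the C14 hydroxyl. Pinnick oxidation of 23 (NaClO2, NaH2PO4, 2-methyl-2-butene) would give the C12 carboxylic acid F1. EDC and N,O-dimethylhydroxylamine hydrochloride would give the Weinreb amide F2. Addition of the dilithio species 25 at −78 °C would give the 13,14-trans 12-oxo lactone F3; here the alkoxide does not acylate on a Weinreb amide, and the chelated tetrahedral adduct holds until the cold acidic quench. F3 is carried on crude. Narasaka–Prasad reduction (Et2BOMe, NaBH4, THF/MeOH, −78 °C) runs through a boron chelate of O14 and O12 that is trans-fused to the lactone and carries all carbon substituents equatorial. Axial hydride delivery should give the 12,14-syn diol, which is 27.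

Step 11. Possible failures:
- 1,2-hydride shift to the C3 ketone, because the C19 oxygen destabilises charge at C4
- opening at C3
- an arrested cascade after the first ring
- loss of a protecting group

The fallback sets out from 13 and comes back at 21. It replaces the cationic event with an oxidative radical bicyclization. Roskamp homologation of 13 (ethyl diazoacetate, SnCl2 cat.) would give the β-keto ester F4. K2CO3/MeI would give the α-methyl β-keto ester F5. Mn(OAc)3/Cu(OAc)2 in AcOH would generate the C4 radical, which closes 6-endo/6-endo. Oxidation of the β-silyl C8 radical with loss of silicon would then give the racemic trans-decalin keto ester F6, with the ester axial at C4. LiAlH4 (hydride from the face opposite the axial C4 and C10 groups) would give the racemic 3-equatorial 3,19-diol F7, and excess TBSOTf/2,6-lutidine would give racemic 21. The two enantiomers would then part as separable diastereomers after step 15, because 24 is enantiopure.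

Step 9. Possible failures: slow turnover and incomplete facial selectivity, the known weakness of allylic alcohols that carry a substituent cis to the hydroxymethyl group. The fallback sets out from 20 and comes back at 20. It secures the absolute configuration by separating diastereomers instead of by catalyst control. Scalemic 20 would be esterified with (S)-O-acetylmandelic acid (DCC, DMAP) to the (S)-O-acetylmandelate ester F8. The diastereomers would be separated by chromatography or crystallization, and LiAlH4 (Et2O, 0 °C) would release enantiopure 20.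

Further compounds
F1 | step 15 | (3R,4R,5S,9R,10S)-3,19-bis(TBSO)-13,14,15,16-tetranorlabd-8(17)-en-12-oic acid | C=C1CC[C@@H]2[C@](C)(CO[Si](C)(C)C(C)(C)C)[C@H](O[Si](C)(C)C(C)(C)C)CC[C@@]2(C)[C@@H]1CC(=O)O
F2 | step 15 | N-methoxy-N-methylamide of F1 | C=C1CC[C@@H]2[C@](C)(CO[Si](C)(C)C(C)(C)C)[C@H](O[Si](C)(C)C(C)(C)C)CC[C@@]2(C)[C@@H]1CC(=O)N(C)OC
F3 | step 15 | 12-oxo analogue of 27 (13,14-trans) | C=C1CC[C@@H]2[C@](C)(CO[Si](C)(C)C(C)(C)C)[C@H](O[Si](C)(C)C(C)(C)C)CC[C@@]2(C)[C@@H]1CC(=O)[C@@H]1C(=O)OC[C@H]1O
F4 | step 11 | ethyl (6E,10Z)-13-(benzyloxy)-6-methyl-3-oxo-10-[(trimethylsilyl)methyl]trideca-6,10-dienoate | CCOC(=O)CC(=O)CC/C(C)=C/CC/C(C[Si](C)(C)C)=C/CCOCc1ccccc1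
F5 | step 11 | ethyl (6E,10Z)-13-(benzyloxy)-2,6-dimethyl-3-oxo-10-[(trimethylsilyl)methyl]trideca-6,10-dienoate (racemic) | CCOC(=O)C(C)C(=O)CC/C(C)=C/CC/C(C[Si](C)(C)C)=C/CCOCc1ccccc1
F6 | step 11 | rac-ethyl 12-(benzyloxy)-3-oxo-13,14,15,16-tetranorlabd-8(17)-en-19-oate (one enantiomer drawn) | C=C1CC[C@@H]2[C@](C)(C(=O)OCC)C(=O)CC[C@@]2(C)[C@@H]1CCOCc3ccccc3
F7 | step 11 | rac-12-(benzyloxy)-13,14,15,16-tetranorlabd-8(17)-ene-3,19-diol (one enantiomer drawn) | C=C1CC[C@@H]2[C@](C)(CO)[C@H](O)CC[C@@]2(C)[C@@H]1CCOCc3ccccc3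
F8 | step 9 | 3-O-[(S)-O-acetylmandeloyl] derivative of 20 | C=C1CC[C@@H]2[C@](C)(CO[Si](C)(C)C(C)(C)C)[C@H](OC(=O)[C@@H](OC(C)=O)c3ccccc3)CC[C@@]2(C)[C@@H]1CCOCc4ccccc4
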